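**Plan** (locants of the target name: five-membered ring C1, C2, C3, C3a, C7a; six-membered ring C3a, C4 to C7, C7a)
1. Retrosynthesis: remove the angelate and acetate esters, then cut C4–C5 and C6–C7 of the cyclohexane in one event. This excises C5–C6 as an enol ether and leaves a fully substituted cyclopentane, which is cut back to (R)-4-silyloxycyclopentenone.
2. Enabling feature: in the six-membered ring the C5–C6 unit lies between C4 and C7. C4 is an sp2 carbon carrying the exocyclic methylene, so it can be an alkenyl radical made from a 1-iodoethenyl group on C3a. The isopropyl group on C7 is the reduced form of a 2-methylprop-1-enyl group on C7a, a radical acceptor that ends as a tertiary radical.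
3. Forward order: five-membered ring first (stereocenters C3a, C7a, C1, C2 in that order), then the six-membered ring by a radical [4+2] annulation with trimethyl(vinyloxy)silane, then redox correction at C6 and the two acylations.
4. Stereochemistry: C3a from the starting enone; C7a and C1 by trans,trans substrate control; C2 by hydride attack anti to the C1 and C3a substituents; C7 in the key step; C6 by equatorial hydride attack on the ketone.
5. Helpers: the acetyl group travels as its dimethyl ketal (no abstractable hydrogen, inert to hydride) and the C2 oxygen as a silyl ether; both are removed in step 11.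

Key step: step 7

Remark on the chemistry: the ring closure of step 7 is not expected to control C6, so 14 and 15 are carried as C6 epimer pairs whose SMILES leave that centre open; both epimers converge in step 8.

Step 1
Reactants: 1 (R)-4-[(tert-butyldimethylsilyl)oxy]cyclopent-2-en-1-one; 2 (1-bromoethenyl)trimethylsilane
Product: 5 (R)-4-[1-(trimethylsilyl)ethenyl]cyclopent-2-en-1-one, via Grignard reagent 3 (not isolated), via silyloxy ketone 4 (not isolated)
Conditions: 2, Mg, THF, 40 °C; CuBr·SMe2 (10 mol %), THF, −78 °C, then 1; H2O quench; then DBU, CH2Cl2, 0 °C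
Reagents that add atoms: (1-bromoethenyl)trimethylsilane (2) C=C(Br)[Si](C)(C)C
Why: Copper-catalysed conjugate addition of the alkenyl Grignard reagent takes place anti to the silyloxy group and base then expels silanol from the β-silyloxy ketone (E1cB), so the oxygen-bearing stereocenter of 1 is exchanged for the carbon-bearing stereocenter that becomes C3a.

Step 2
Reactants: 5 (R)-4-[1-(trimethylsilyl)ethenyl]cyclopent-2-en-1-one
Product: 6 (R)-4-(1-iodoethenyl)cyclopent-2-en-1-one
Conditions: NIS, MeCN/ClCH2CN (4:1), 0 °C to rt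
Reagents that add atoms: N-iodosuccinimide O=C1CCC(=O)N1I
Why: Ipso iododesilylation of the 1,1-disubstituted alkenylsilane proceeds through the β-silyl cation and gives the 2-iodoalk-1-ene, while the electron-poor enone double bond should not react with the electrophile.

Step 3
Reactants: 6 (R)-4-(1-iodoethenyl)cyclopent-2-en-1-one; 7 (2-methylprop-1-en-1-yl)magnesium bromide
Product: 8 {[(3R,4R)-4-(1-iodoethenyl)-3-(2-methylprop-1-en-1-yl)cyclopent-1-en-1-yl]oxy}trimethylsilane
Conditions: 7 (0.5 M in THF), CuBr·SMe2 (10 mol %), Me3SiCl, THF, −78 °C; Et3N, non-aqueous work-up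
Reagents that add atoms: (2-methylprop-1-en-1-yl)magnesium bromide (7) CC(C)=C[Mg]Br; chlorotrimethylsilane C[Si](C)(C)Cl
Why: Chlorosilane-accelerated copper-catalysed conjugate addition should be much faster than any reaction at the alkenyl iodide at −78 °C and places the 2-methylprop-1-enyl group on the face opposite the C4 substituent (future C7a trans to C3a), the enolate being fixed as the silyl enol ether.

Step 4
Reactants: 8 {[(3R,4R)-4-(1-iodoethenyl)-3-(2-methylprop-1-en-1-yl)cyclopent-1-en-1-yl]oxy}trimethylsilane; 9 1,1,1-trimethoxyethane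
Product: 10 (2R,3R,4R)-2-(1,1-dimethoxyethyl)-4-(1-iodoethenyl)-3-(2-methylprop-1-en-1-yl)cyclopentan-1-one
Conditions: 9, Me3SiOTf (10 mol %), CH2Cl2, −78 °C; then Et3N
Reagents that add atoms: 1,1,1-trimethoxyethane (9) CC(OC)(OC)OC
Why: Mukaiyama-type condensation of the silyl enol ether with the 1,1-dimethoxyethyl cation released from the orthoester introduces the acetyl carbon in ketal form anti to the neighbouring alkenyl group, the usual 2,3-trans outcome of enolate trapping on a 3-substituted cyclopentanone (future C1).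

Step 5
Reactants: 10 (2R,3R,4R)-2-(1,1-dimethoxyethyl)-4-(1-iodoethenyl)-3-(2-methylprop-1-en-1-yl)cyclopentan-1-one
Product: 11 (1S,2R,3R,4R)-2-(1,1-dimethoxyethyl)-4-(1-iodoethenyl)-3-(2-methylprop-1-en-1-yl)cyclopentan-1-ol
Conditions: LiBH(s-Bu)3 (L-Selectride), THF, −78 °C; then H2O
Reagents that add atoms: none
Why: The hindered hydride attacks the cyclopentanone from the face opposite the ketal side chain and the iodoalkenyl group, which lie on the same face, and so should give the alcohol cis to the side chain (future C2).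

Step 6
Reactants: 11 (1S,2R,3R,4R)-2-(1,1-dimethoxyethyl)-4-(1-iodoethenyl)-3-(2-methylprop-1-en-1-yl)cyclopentan-1-ol
Product: 12 tert-butyl{[(1S,2R,3R,4R)-2-(1,1-dimethoxyethyl)-4-(1-iodoethenyl)-3-(2-methylprop-1-en-1-yl)cyclopentyl]oxy}dimethylsilane
Conditions: t-BuMe2SiCl, imidazole, DMAP (cat.), DMF, 40 °C
Reagents that add atoms: tert-butyldimethylsilyl chloride CC(C)(C)[Si](C)(C)Cl
Why: Routine silylation masks the secondary alcohol through the radical, oxidation and hydride steps and is not expected to disturb the ketal or the alkenyl iodide.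

Step 7
Reactants: 12 tert-butyl{[(1S,2R,3R,4R)-2-(1,1-dimethoxyethyl)-4-(1-iodoethenyl)-3-(2-methylprop-1-en-1-yl)cyclopentyl]oxy}dimethylsilane; 13 trimethyl(vinyloxy)silane
Product: 15 (1R,2S,3aR,6RS,7S,7aR)-2-[(tert-butyldimethylsilyl)oxy]-1-(1,1-dimethoxyethyl)-4-methylidene-7-(propan-2-yl)octahydro-1H-inden-6-ol (both C6 epimers), via silyl ether 14 (not isolated)
Conditions: 13/benzene (1:1, 13 in large excess), 80 °C, Bu3SnH and AIBN added over 10 h by syringe pump; then K2CO3 (cat.), MeOH, rt
Reagents that add atoms: trimethyl(vinyloxy)silane (13) C=CO[Si](C)(C)C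
Why: Proposed new method: Bu3Sn• abstracts iodine from 12, the σ-type alkenyl radical at C4 adds to the unsubstituted terminus of enol ether 13 (bond C4–C5), the α-silyloxy radical at C6 closes onto the proximal alkene carbon of the 2-methylprop-1-enyl group (bond C6–C7), and the tertiary radical takes hydrogen from Bu3SnH to become the isopropyl CH, after which methanolysis frees the C6 hydroxyl. The closest known chemistry is the tin hydride radical annulation (intermolecular addition followed by exo ring closure) and the Meerwein-type addition of σ-radicals to enol ethers; what is new is their combination with an alkenyl radical as a formal [4+2] construction of a methylenecyclohexane. The only ring closed is the cyclohexane, by 6-exo-trig attack, the 7-endo alternative being disfavoured because it would attack the fully substituted alkene carbon and leave a secondary radical. C7 is set by the substrate: A(1,3) strain keeps the C7a–H bond in the plane of the trisubstituted alkene, the tether from C3a reaches only the π face turned toward C3a, and the chair transition state leaves the future isopropyl group equatorial with C7–H anti to C7a–H, the trans ring fusion being already fixed in 12; C6 is not controlled and both epimers converge in step 8. The step needs intermolecular addition to outrun hydrogen transfer to the alkenyl radical and ring closure to outrun reduction of the C6 radical; this should be secured by the enol ether as cosolvent (it does not homopolymerize under radical conditions), by slow addition of Bu3SnH, and by the ketal carbon on C1, which offers no hydrogen to the cis-disposed alkenyl radical.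

Step 8
Reactants: 15 (1R,2S,3aR,6RS,7S,7aR)-2-[(tert-butyldimethylsilyl)oxy]-1-(1,1-dimethoxyethyl)-4-methylidene-7-(propan-2-yl)octahydro-1H-inden-6-ol
Product: 16 (1R,2S,3aR,7S,7aR)-2-[(tert-butyldimethylsilyl)oxy]-1-(1,1-dimethoxyethyl)-4-methylidene-7-(propan-2-yl)octahydro-1H-inden-6-one
Conditions: Dess–Martin periodinane, NaHCO3, CH2Cl2, 0 °C
Reagents that add atoms: none
Why: Buffered Dess–Martin oxidation converts both C6 epimers into the single ketone under neutral conditions that should not move the exocyclic double bond into conjugation or touch the ketal.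

Step 9
Reactants: 16 (1R,2S,3aR,7S,7aR)-2-[(tert-butyldimethylsilyl)oxy]-1-(1,1-dimethoxyethyl)-4-methylidene-7-(propan-2-yl)octahydro-1H-inden-6-one
Product: 17 (1R,2S,3aR,6R,7S,7aR)-2-[(tert-butyldimethylsilyl)oxy]-1-(1,1-dimethoxyethyl)-4-methylidene-7-(propan-2-yl)octahydro-1H-inden-6-ol
Conditions: LiBH(s-Bu)3 (L-Selectride), THF, −78 °C; then H2O
Reagents that add atoms: none
Why: As in the conversion of menthone into neomenthol, the bulky trialkylborohydride approaches the cyclohexanone along the equatorial trajectory and should give the axial C6 alcohol cis to the equatorial isopropyl group.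

Step 10
Reactants: 17 (1R,2S,3aR,6R,7S,7aR)-2-[(tert-butyldimethylsilyl)oxy]-1-(1,1-dimethoxyethyl)-4-methylidene-7-(propan-2-yl)octahydro-1H-inden-6-ol
Product: 18 (1R,2S,3aR,6R,7S,7aR)-2-[(tert-butyldimethylsilyl)oxy]-1-(1,1-dimethoxyethyl)-4-methylidene-7-(propan-2-yl)octahydro-1H-inden-6-yl acetate
Conditions: Ac2O, Et3N, DMAP (cat.), CH2Cl2, rt
Reagents that add atoms: acetic anhydride CC(=O)OC(C)=O
Why: DMAP-catalysed acetylation of the hindered axial alcohol is standard and the ketal and silyl ether are inert to it.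

Step 11
Reactants: 18 (1R,2S,3aR,6R,7S,7aR)-2-[(tert-butyldimethylsilyl)oxy]-1-(1,1-dimethoxyethyl)-4-methylidene-7-(propan-2-yl)octahydro-1H-inden-6-yl acetate
Product: 19 (1R,2S,3aR,6R,7S,7aR)-1-acetyl-2-hydroxy-4-methylidene-7-(propan-2-yl)octahydro-1H-inden-6-yl acetate
Conditions: aq. HF (48 %), MeCN, 0 °C to rt
Reagents that add atoms: water O
Why: Aqueous HF cleaves the secondary silyl ether and hydrolyses the acyclic dimethyl ketal in the same operation, while the acetate and the 1,1-disubstituted alkene should be stable to these mildly acidic conditions.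

Step 12
Reactants: 19 (1R,2S,3aR,6R,7S,7aR)-1-acetyl-2-hydroxy-4-methylidene-7-(propan-2-yl)octahydro-1H-inden-6-yl acetate; 20 angelic acid
Product: 22 (1R,2S,3aR,6R,7S,7aR)-1-acetyl-6-(acetyloxy)-4-methylidene-7-(propan-2-yl)octahydro-1H-inden-2-yl (2Z)-2-methylbut-2-enoate, via mixed anhydride 21 (not isolated)
Conditions: 20, 2,4,6-trichlorobenzoyl chloride, Et3N, toluene, rt; then 19, DMAP, toluene, 60 °C
Reagents that add atoms: angelic acid (20) C/C=C(/C)C(=O)O
Why: Yamaguchi esterification through the preformed mixed anhydride acylates the secondary alcohol under conditions known to keep the Z geometry of angelic acid and mild enough to spare the β-acyloxy ketone.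

**Compound list**
1 | (R)-4-[(tert-butyldimethylsilyl)oxy]cyclopent-2-en-1-one | O=C1C=C[C@H](O[Si](C)(C)C(C)(C)C)C1 | starting material
2 | (1-bromoethenyl)trimethylsilane | C=C(Br)[Si](C)(C)C | starting material
3 | [1-(trimethylsilyl)ethenyl]magnesium bromide | C=C([Mg]Br)[Si](C)(C)C | intermediate
4 | (3R,4R)-4-[(tert-butyldimethylsilyl)oxy]-3-[1-(trimethylsilyl)ethenyl]cyclopentan-1-one | C=C([Si](C)(C)C)[C@@H]1CC(=O)C[C@H]1O[Si](C)(C)C(C)(C)C | intermediate
5 | (R)-4-[1-(trimethylsilyl)ethenyl]cyclopent-2-en-1-one | C=C([Si](C)(C)C)[C@@H]1CC(=O)C=C1 | intermediate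
6 | (R)-4-(1-iodoethenyl)cyclopent-2-en-1-one | C=C(I)[C@@H]1CC(=O)C=C1 | intermediate
7 | (2-methylprop-1-en-1-yl)magnesium bromide | CC(C)=C[Mg]Br | starting material
8 | {[(3R,4R)-4-(1-iodoethenyl)-3-(2-methylprop-1-en-1-yl)cyclopent-1-en-1-yl]oxy}trimethylsilane | C=C(I)[C@@H]1CC(O[Si](C)(C)C)=C[C@H]1C=C(C)C | intermediate
9 | 1,1,1-trimethoxyethane (trimethyl orthoacetate) | CC(OC)(OC)OC | starting material
10 | (2R,3R,4R)-2-(1,1-dimethoxyethyl)-4-(1-iodoethenyl)-3-(2-methylprop-1-en-1-yl)cyclopentan-1-one | C=C(I)[C@@H]1CC(=O)[C@H](C(C)(OC)OC)[C@H]1C=C(C)C | intermediate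
11 | (1S,2R,3R,4R)-2-(1,1-dimethoxyethyl)-4-(1-iodoethenyl)-3-(2-methylprop-1-en-1-yl)cyclopentan-1-ol | C=C(I)[C@@H]1C[C@H](O)[C@H](C(C)(OC)OC)[C@H]1C=C(C)C | intermediate
12 | tert-butyl{[(1S,2R,3R,4R)-2-(1,1-dimethoxyethyl)-4-(1-iodoethenyl)-3-(2-methylprop-1-en-1-yl)cyclopentyl]oxy}dimethylsilane | C=C(I)[C@@H]1C[C@H](O[Si](C)(C)C(C)(C)C)[C@H](C(C)(OC)OC)[C@H]1C=C(C)C | intermediate
13 | trimethyl(vinyloxy)silane | C=CO[Si](C)(C)C | starting material
14 | tert-butyl{[(1R,2S,3aR,6RS,7S,7aR)-1-(1,1-dimethoxyethyl)-4-methylidene-7-(propan-2-yl)-6-[(trimethylsilyl)oxy]octahydro-1H-inden-2-yl]oxy}dimethylsilane (C6 epimer pair) | C=C1CC(O[Si](C)(C)C)[C@@H](C(C)C)[C@@H]2[C@@H](C(C)(OC)OC)[C@@H](O[Si](C)(C)C(C)(C)C)C[C@@H]12 | intermediate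
15 | (1R,2S,3aR,6RS,7S,7aR)-2-[(tert-butyldimethylsilyl)oxy]-1-(1,1-dimethoxyethyl)-4-methylidene-7-(propan-2-yl)octahydro-1H-inden-6-ol (C6 epimer pair) | C=C1CC(O)[C@@H](C(C)C)[C@@H]2[C@@H](C(C)(OC)OC)[C@@H](O[Si](C)(C)C(C)(C)C)C[C@@H]12 | intermediate
16 | (1R,2S,3aR,7S,7aR)-2-[(tert-butyldimethylsilyl)oxy]-1-(1,1-dimethoxyethyl)-4-methylidene-7-(propan-2-yl)octahydro-1H-inden-6-one | C=C1CC(=O)[C@@H](C(C)C)[C@@H]2[C@@H](C(C)(OC)OC)[C@@H](O[Si](C)(C)C(C)(C)C)C[C@@H]12 | intermediate
17 | (1R,2S,3aR,6R,7S,7aR)-2-[(tert-butyldimethylsilyl)oxy]-1-(1,1-dimethoxyethyl)-4-methylidene-7-(propan-2-yl)octahydro-1H-inden-6-ol | C=C1C[C@@H](O)[C@@H](C(C)C)[C@@H]2[C@@H](C(C)(OC)OC)[C@@H](O[Si](C)(C)C(C)(C)C)C[C@@H]12 | intermediate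
18 | (1R,2S,3aR,6R,7S,7aR)-2-[(tert-butyldimethylsilyl)oxy]-1-(1,1-dimethoxyethyl)-4-methylidene-7-(propan-2-yl)octahydro-1H-inden-6-yl acetate | C=C1C[C@@H](OC(C)=O)[C@@H](C(C)C)[C@@H]2[C@@H](C(C)(OC)OC)[C@@H](O[Si](C)(C)C(C)(C)C)C[C@@H]12 | intermediate
19 | (1R,2S,3aR,6R,7S,7aR)-1-acetyl-2-hydroxy-4-methylidene-7-(propan-2-yl)octahydro-1H-inden-6-yl acetate | C=C1C[C@@H](OC(C)=O)[C@@H](C(C)C)[C@@H]2[C@@H](C(C)=O)[C@@H](O)C[C@@H]12 | intermediate
20 | angelic acid, (2Z)-2-methylbut-2-enoic acid | C/C=C(/C)C(=O)O | starting material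
21 | (2Z)-2-methylbut-2-enoic 2,4,6-trichlorobenzoic anhydride | C/C=C(/C)C(=O)OC(=O)c1c(Cl)cc(Cl)cc1Cl | intermediate
22 | (1R,2S,3aR,6R,7S,7aR)-1-acetyl-6-(acetyloxy)-4-methylidene-7-(propan-2-yl)octahydro-1H-inden-2-yl (2Z)-2-methylbut-2-enoate | C=C1C[C@@H](OC(C)=O)[C@@H](C(C)C)[C@@H]2[C@@H](C(C)=O)[C@@H](OC(=O)/C(C)=C\C)C[C@@H]12 | target

Total step count: 12. Longest linear sequence: 12 steps (1 to 22).

**Steps most likely to fail**

Step 7. Hydrogen transfer to the alkenyl radical before it meets the enol ether, internal 1,5- or 1,6-hydrogen shifts (from C7a–H or the allylic methyl groups), or reduction of the C6 radical before ring closure would leave deiodinated or open-chain material. The fallback forms the two bonds separately by known reactions. It sets out from 12: Stille coupling with tributyl(vinyl)stannane (Pd(PPh3)4, CuI, DMF) should give the buta-1,3-dien-2-yl analogue of 12 F1. 9-BBN followed by NaOH/H2O2 hydroborates only the monosubstituted vinyl group and gives the 4-hydroxybut-1-en-2-yl analogue of 12 F2. Buffered Dess–Martin oxidation gives the 4-oxobut-1-en-2-yl analogue of 12 F3. SmI2/HMPA/t-BuOH in THF then closes C6–C7 by ketyl–olefin cyclization, the tertiary organosamarium being protonated to the isopropyl group, and the route is rejoined at 15.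

Step 4. Slow capture of the stabilized dimethoxyethyl cation and loss of methanol from the β-keto ketal to a vinylogous ester would erase the C1 stereocenter. The fallback attaches the acetyl carbon before the conjugate addition and sets out from 5. α-Iodination (I2, pyridine, CH2Cl2) gives (R)-2-iodo-4-[1-(trimethylsilyl)ethenyl]cyclopent-2-en-1-one F4. Stille coupling with tributyl(1-ethoxyvinyl)stannane (Pd(PPh3)4, CuI, DMF) gives (R)-2-(1-ethoxyethenyl)-4-[1-(trimethylsilyl)ethenyl]cyclopent-2-en-1-one F5. Pyridinium p-toluenesulfonate in methanol converts it into (R)-2-(1,1-dimethoxyethyl)-4-[1-(trimethylsilyl)ethenyl]cyclopent-2-en-1-one F6. NIS iododesilylation gives (R)-2-(1,1-dimethoxyethyl)-4-(1-iodoethenyl)cyclopent-2-en-1-one F7. Copper-catalysed addition of 7 anti to the C4 substituent and protonation of the enolate to the trans,trans ketone rejoins the route at 10.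

Step 12. Z to E isomerization of the angeloyl unit during acyl transfer, or β-elimination of the activated β-hydroxy ketone, would erode the last step. The fallback builds the Z alkene on the ester and unmasks the ketone last; it sets out from 18. Bu4NF buffered with AcOH in THF removes the silyl group and gives the C2 alcohol with the ketal intact F8. DCC/DMAP esterification with 2-[bis(2,2,2-trifluoroethoxy)phosphoryl]propanoic acid gives the phosphonopropanoate of that alcohol F9. Still–Gennari olefination (KN(SiMe3)2, 18-crown-6, acetaldehyde, THF, −78 °C) gives the angelate still carrying the dimethyl ketal F10. Pyridinium p-toluenesulfonate in wet acetone then frees the acetyl group and rejoins the route at 22.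

**Further compounds**
F1 | step 7 | tert-butyl{[4-(buta-1,3-dien-2-yl)-2-(1,1-dimethoxyethyl)-3-(2-methylprop-1-en-1-yl)cyclopentyl]oxy}dimethylsilane, configuration as in 12 | C=CC(=C)[C@@H]1C[C@H](O[Si](C)(C)C(C)(C)C)[C@H](C(C)(OC)OC)[C@H]1C=C(C)C
F2 | step 7 | 3-[4-[(tert-butyldimethylsilyl)oxy]-3-(1,1-dimethoxyethyl)-2-(2-methylprop-1-en-1-yl)cyclopentyl]but-3-en-1-ol, configuration as in 12 | OCCC(=C)[C@@H]1C[C@H](O[Si](C)(C)C(C)(C)C)[C@H](C(C)(OC)OC)[C@H]1C=C(C)C
F3 | step 7 | 3-[4-[(tert-butyldimethylsilyl)oxy]-3-(1,1-dimethoxyethyl)-2-(2-methylprop-1-en-1-yl)cyclopentyl]but-3-enal, configuration as in 12 | O=CCC(=C)[C@@H]1C[C@H](O[Si](C)(C)C(C)(C)C)[C@H](C(C)(OC)OC)[C@H]1C=C(C)C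
F4 | step 4 | (R)-2-iodo-4-[1-(trimethylsilyl)ethenyl]cyclopent-2-en-1-one | C=C([Si](C)(C)C)[C@@H]1CC(=O)C(I)=C1
F5 | step 4 | (R)-2-(1-ethoxyethenyl)-4-[1-(trimethylsilyl)ethenyl]cyclopent-2-en-1-one | C=C([Si](C)(C)C)[C@@H]1CC(=O)C(C(=C)OCC)=C1
F6 | step 4 | (R)-2-(1,1-dimethoxyethyl)-4-[1-(trimethylsilyl)ethenyl]cyclopent-2-en-1-one | C=C([Si](C)(C)C)[C@@H]1CC(=O)C(C(C)(OC)OC)=C1
F7 | step 4 | (R)-2-(1,1-dimethoxyethyl)-4-(1-iodoethenyl)cyclopent-2-en-1-one | C=C(I)[C@@H]1CC(=O)C(C(C)(OC)OC)=C1
F8 | step 12 | (1R,2S,3aR,6R,7S,7aR)-1-(1,1-dimethoxyethyl)-2-hydroxy-4-methylidene-7-(propan-2-yl)octahydro-1H-inden-6-yl acetate | C=C1C[C@@H](OC(C)=O)[C@@H](C(C)C)[C@@H]2[C@@H](C(C)(OC)OC)[C@@H](O)C[C@@H]12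
F9 | step 12 | 2-[bis(2,2,2-trifluoroethoxy)phosphoryl]propanoate ester of F8 (phosphonate α-carbon unassigned) | C=C1C[C@@H](OC(C)=O)[C@@H](C(C)C)[C@@H]2[C@@H](C(C)(OC)OC)[C@@H](OC(=O)C(C)P(=O)(OCC(F)(F)F)OCC(F)(F)F)C[C@@H]12
F10 | step 12 | (1R,2S,3aR,6R,7S,7aR)-6-(acetyloxy)-1-(1,1-dimethoxyethyl)-4-methylidene-7-(propan-2-yl)octahydro-1H-inden-2-yl (2Z)-2-methylbut-2-enoate | C=C1C[C@@H](OC(C)=O)[C@@H](C(C)C)[C@@H]2[C@@H](C(C)(OC)OC)[C@@H](OC(=O)/C(C)=C\C)C[C@@H]12
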